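**Retrosynthetic overview**
- The CH2OH and all phenols are released last by one hydride reduction of a tris-pivalate methyl ester. The stilbene C–C bond is made just before, by direct C5–H alkenylation of the dihydrobenzofuran ester with a 3,5-diacyloxystyrene.
- The dihydrofuran ring comes from oxidative ring contraction (1,2-aryl shift) of a (2R)-flavanone: C2 is carried over and C3 is set trans during the shift.
- The flavanone comes from asymmetric rhodium-catalysed 1,4-addition of an arylboronic acid to 8-methoxychromone, which sets C2.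
- The chromone is built from 2-bromophenol and ethyl propiolate. The boronic acid and the styrene both come from resorcinol by sterically controlled C–H borylation, the styrene with vinyl bromide.
- Ring order: the three benzene rings are bought; the pyranone ring is closed first and then contracted to the dihydrofuran ring.

Assumption: the (R)-configured bisphosphine delivers the aryl group to the chromone face that gives the (2R)-flavanone, as the facial model for cyclic enones predicts; if the measured sense is opposite, the (S)-ligand is used.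

**Route**

Step 1
Reactants: 1 2-bromophenol
Product: 2 2-methoxyphenol
Conditions: NaOMe, CuBr (10 mol%), MeOH/DMF, 110 °C; aq. HCl work-up
Reagents that add atoms: sodium methoxide [Na+].[O-]C
Why: Copper-catalysed Ullmann-type methoxylation of the aryl bromide, which tolerates the ortho phenoxide; no stereocentre is formed.

Step 2
Reactants: 2 2-methoxyphenol + 3 ethyl propiolate
Product: 4 ethyl (E)-3-(2-methoxyphenoxy)prop-2-enoate
Conditions: DABCO (10 mol%), CH2Cl2, 0 °C to rt
Reagents that add atoms: none
Why: Amine-catalysed oxa-Michael addition of the phenol to the ynoate gives the (E)-aryloxyacrylate.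

Step 3
Reactants: 4 ethyl (E)-3-(2-methoxyphenoxy)prop-2-enoate
Product: 6 8-methoxy-4H-chromen-4-one, via (E)-3-(2-methoxyphenoxy)prop-2-enoic acid 5 (not isolated)
Conditions: NaOH, EtOH/H2O, rt; aq. HCl; then Eaton's reagent (P2O5 in MeSO3H) as solvent, 70 °C
Reagents that add atoms: none
Why: Saponification followed by intramolecular Friedel–Crafts acylation at the only free position ortho to the aryl ether oxygen closes the pyranone ring after acid-mediated E/Z equilibration.

Step 4
Reactants: 7 resorcinol
Product: 8 1,3-dimethoxybenzene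
Conditions: MeI, K2CO3, acetone, reflux
Reagents that add atoms: iodomethane CI
Why: Williamson etherification of both phenols.

Step 5
Reactants: 8 1,3-dimethoxybenzene
Product: 12 2,6-dimethoxyphenyl 2,2-dimethylpropanoate, via 2,6-dimethoxyphenyllithium 9 (not isolated), via dimethyl 2,6-dimethoxyphenylboronate 10 (not isolated), via 2,6-dimethoxyphenol 11 (not isolated)
Conditions: n-BuLi, THF, 0 °C to rt; B(OMe)3, −78 °C to rt; 30% H2O2, AcOH, 0 °C; extractive work-up, then PivCl, Et3N, DMAP (cat.), CH2Cl2, rt
Reagents that add atoms: hydrogen peroxide OO; pivaloyl chloride CC(C)(C)C(=O)Cl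
Why: Directed ortho-metalation between the two methoxy groups, borylation and oxidative boron-to-oxygen migration give the phenol, which is acylated crude to a hindered ester that survives the later acidic, oxidative and mildly basic steps.

Step 6
Reactants: 12 2,6-dimethoxyphenyl 2,2-dimethylpropanoate
Product: 14 [4-(2,2-dimethylpropanoyloxy)-3,5-dimethoxyphenyl]boronic acid, via pinacol boronate 13 (not isolated)
Conditions: [Ir(OMe)(cod)]2 (1.5 mol%), 4,4'-di-tert-butyl-2,2'-bipyridine (3 mol%), B2pin2 (0.7 equiv), THF, 80 °C; then NaIO4, 1 M aq. HCl, THF/H2O, rt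
Reagents that add atoms: bis(pinacolato)diboron CC1(C)OB(OC1(C)C)B1OC(C)(C)C(C)(C)O1; water O
Why: Sterically controlled iridium-catalysed C–H borylation occurs only at C4, the one C–H without an ortho substituent, and periodate cleavage of the pinacol ester gives the boronic acid.

Step 7
Reactants: 6 8-methoxy-4H-chromen-4-one + 14 [4-(2,2-dimethylpropanoyloxy)-3,5-dimethoxyphenyl]boronic acid
Product: 15 4-[(2R)-8-methoxy-4-oxo-3,4-dihydro-2H-chromen-2-yl]-2,6-dimethoxyphenyl 2,2-dimethylpropanoate
Conditions: [Rh(OH)(cod)]2 (1.5 mol%), (R)-MeO-F12-BIPHEP (3.3 mol%), 14 (1.5 equiv), toluene/H2O (10:1), 30 °C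
Reagents that add atoms: none
Why: Rhodium-catalysed asymmetric conjugate addition (Hayashi–Miyaura reaction): the aryl–rhodium species carrying the (R)-bisphosphine inserts the chromone C2=C3 bond from one face and hydrolysis gives the (2R)-flavanone, while the electron-poor ligand and base-free medium suppress 1,2-addition, pivalate loss and retro-oxa-Michael racemisation.

Step 8
Reactants: 15 4-[(2R)-8-methoxy-4-oxo-3,4-dihydro-2H-chromen-2-yl]-2,6-dimethoxyphenyl 2,2-dimethylpropanoate
Product: 17 methyl (2R,3R)-2-[4-(2,2-dimethylpropanoyloxy)-3,5-dimethoxyphenyl]-7-methoxy-2,3-dihydro-1-benzofuran-3-carboxylate, via enol ether 16 (not isolated)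
Conditions: PhI(OAc)2 (1.2 equiv), HC(OMe)3, conc. H2SO4 (2 equiv), 0 °C to rt
Reagents that add atoms: trimethyl orthoformate COC(OC)OC
Why: Known oxidative ring contraction of flavanones by a trivalent-iodine-induced 1,2-aryl shift: the enol ether is attacked at C3 anti to the C2 aryl group, methanol adds at C4, and the ring carbon C4a migrates from C4 to C3 with inversion, antiperiplanar to the equatorial C–I bond, so the ester ends up trans to the aryl group (3R) with C2 untouched, and the acyloxy group on the C2 aryl ring disfavours its competing shift.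

Step 9
Reactants: 7 resorcinol
Product: 18 benzene-1,3-diyl bis(2,2-dimethylpropanoate)
Conditions: PivCl (2.2 equiv), Et3N, DMAP (cat.), CH2Cl2, 0 °C to rt
Reagents that add atoms: pivaloyl chloride CC(C)(C)C(=O)Cl
Why: Standard acylation of both phenols.

Step 10
Reactants: 18 benzene-1,3-diyl bis(2,2-dimethylpropanoate) + 19 vinyl bromide
Product: 21 5-ethenylbenzene-1,3-diyl bis(2,2-dimethylpropanoate), via pinacol boronate 20 (not isolated)
Conditions: [Ir(OMe)(cod)]2 (1.5 mol%), 4,4'-di-tert-butyl-2,2'-bipyridine (3 mol%), B2pin2 (0.7 equiv), THF, 80 °C; then vinyl bromide (1 M in THF, 3 equiv), Pd(dppf)Cl2 (3 mol%), aq. K3PO4, 60 °C, sealed tube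
Reagents that add atoms: none
Why: Sterically controlled C–H borylation at C5, the only C–H meta to both ester groups, followed in the same flask by Suzuki–Miyaura coupling with vinyl bromide.

Step 11
Reactants: 17 methyl (2R,3R)-2-[4-(2,2-dimethylpropanoyloxy)-3,5-dimethoxyphenyl]-7-methoxy-2,3-dihydro-1-benzofuran-3-carboxylate + 21 5-ethenylbenzene-1,3-diyl bis(2,2-dimethylpropanoate)
Product: 22 methyl (2R,3R)-5-{(E)-2-[3,5-bis(2,2-dimethylpropanoyloxy)phenyl]ethenyl}-2-[4-(2,2-dimethylpropanoyloxy)-3,5-dimethoxyphenyl]-7-methoxy-2,3-dihydro-1-benzofuran-3-carboxylate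
Conditions: Pd(OAc)2 (10 mol%), 3-methyl-2-(phenylthio)butanoic acid (10 mol%), 21 (2 equiv), tert-butyl perbenzoate (1.2 equiv), AcOH, 80 °C
Reagents that add atoms: none
Why: Proposed new method: a non-directed dehydrogenative Heck (Fujiwara–Moritani) alkenylation with the complex arene 17 as limiting reagent, in which the thioether–carboxylate ligand speeds concerted metalation–deprotonation by divalent palladium at the most electron-rich, least hindered C–H bond; C5–H (para to the ring oxygen) is the only aromatic C–H in 17 and 21 without an ortho substituent, so the aryl–palladium forms there, inserts the styrene syn and β-hydride elimination gives the (E)-stilbene while the perester returns zerovalent palladium to the divalent state; the closest known reaction type is ligand-enabled non-directed C–H olefination of simple alkoxyarenes with acrylates, not yet shown on a polyoxygenated 2-aryl-2,3-dihydrobenzofuran or with a styrene partner, and no stereocentre is touched.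

Step 12
Reactants: 22 methyl (2R,3R)-5-{(E)-2-[3,5-bis(2,2-dimethylpropanoyloxy)phenyl]ethenyl}-2-[4-(2,2-dimethylpropanoyloxy)-3,5-dimethoxyphenyl]-7-methoxy-2,3-dihydro-1-benzofuran-3-carboxylate
Product: 23 gnetucleistol F
Conditions: LiAlH4 (6 equiv), THF, −20 to 0 °C; aq. Rochelle salt work-up
Reagents that add atoms: none
Why: Hydride reduction of the methyl ester to CH2OH, which also cleaves the three aryl pivalates; only carbonyl groups are attacked, so C2 and C3 keep their configuration (the 3R ester becomes the 3S hydroxymethyl compound by a change of substituent priority only).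

**Compound list**
1 | 2-bromophenol | Oc1ccccc1Br | starting material
2 | 2-methoxyphenol | COc1ccccc1O | intermediate
3 | ethyl propiolate | C#CC(=O)OCC | starting material
4 | ethyl (E)-3-(2-methoxyphenoxy)prop-2-enoate | CCOC(=O)/C=C/Oc1ccccc1OC | intermediate
5 | (E)-3-(2-methoxyphenoxy)prop-2-enoic acid | OC(=O)/C=C/Oc1ccccc1OC | intermediate
6 | 8-methoxy-4H-chromen-4-one | O=c1ccoc2c(OC)cccc12 | intermediate
7 | resorcinol (benzene-1,3-diol) | Oc1cccc(O)c1 | starting material
8 | 1,3-dimethoxybenzene | COc1cccc(OC)c1 | intermediate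
9 | 2,6-dimethoxyphenyllithium | [Li]c1c(OC)cccc1OC | intermediate
10 | dimethyl (2,6-dimethoxyphenyl)boronate | COB(OC)c1c(OC)cccc1OC | intermediate
11 | 2,6-dimethoxyphenol | COc1cccc(OC)c1O | intermediate
12 | 2,6-dimethoxyphenyl 2,2-dimethylpropanoate | COc1cccc(OC)c1OC(=O)C(C)(C)C | intermediate
13 | 2,6-dimethoxy-4-(4,4,5,5-tetramethyl-1,3,2-dioxaborolan-2-yl)phenyl 2,2-dimethylpropanoate | COc1cc(B2OC(C)(C)C(C)(C)O2)cc(OC)c1OC(=O)C(C)(C)C | intermediate
14 | [4-(2,2-dimethylpropanoyloxy)-3,5-dimethoxyphenyl]boronic acid | COc1cc(B(O)O)cc(OC)c1OC(=O)C(C)(C)C | intermediate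
15 | 4-[(2R)-8-methoxy-4-oxo-3,4-dihydro-2H-chromen-2-yl]-2,6-dimethoxyphenyl 2,2-dimethylpropanoate | COc1cccc2C(=O)C[C@H](c3cc(OC)c(OC(=O)C(C)(C)C)c(OC)c3)Oc12 | intermediate
16 | 4-[(2R)-4,8-dimethoxy-2H-chromen-2-yl]-2,6-dimethoxyphenyl 2,2-dimethylpropanoate | COC1=C[C@H](c2cc(OC)c(OC(=O)C(C)(C)C)c(OC)c2)Oc2c(OC)cccc12 | intermediate
17 | methyl (2R,3R)-2-[4-(2,2-dimethylpropanoyloxy)-3,5-dimethoxyphenyl]-7-methoxy-2,3-dihydro-1-benzofuran-3-carboxylate | COc1cc([C@@H]2Oc3c(OC)cccc3[C@H]2C(=O)OC)cc(OC)c1OC(=O)C(C)(C)C | intermediate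
18 | benzene-1,3-diyl bis(2,2-dimethylpropanoate) | CC(C)(C)C(=O)Oc1cccc(OC(=O)C(C)(C)C)c1 | intermediate
19 | vinyl bromide (bromoethene) | C=CBr | starting material
20 | 5-(4,4,5,5-tetramethyl-1,3,2-dioxaborolan-2-yl)benzene-1,3-diyl bis(2,2-dimethylpropanoate) | CC(C)(C)C(=O)Oc1cc(B2OC(C)(C)C(C)(C)O2)cc(OC(=O)C(C)(C)C)c1 | intermediate
21 | 5-ethenylbenzene-1,3-diyl bis(2,2-dimethylpropanoate) | C=Cc1cc(OC(=O)C(C)(C)C)cc(OC(=O)C(C)(C)C)c1 | intermediate
22 | methyl (2R,3R)-5-{(E)-2-[3,5-bis(2,2-dimethylpropanoyloxy)phenyl]ethenyl}-2-[4-(2,2-dimethylpropanoyloxy)-3,5-dimethoxyphenyl]-7-methoxy-2,3-dihydro-1-benzofuran-3-carboxylate | COc1cc([C@@H]2Oc3c(OC)cc(/C=C/c4cc(OC(=O)C(C)(C)C)cc(OC(=O)C(C)(C)C)c4)cc3[C@H]2C(=O)OC)cc(OC)c1OC(=O)C(C)(C)C | intermediate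
23 | gnetucleistol F, 5-[(E)-2-[(2R,3S)-2-(4-hydroxy-3,5-dimethoxyphenyl)-3-(hydroxymethyl)-7-methoxy-2,3-dihydro-1-benzofuran-5-yl]ethenyl]benzene-1,3-diol | COc1cc([C@@H]2Oc3c(OC)cc(/C=C/c4cc(O)cc(O)c4)cc3[C@H]2CO)cc(OC)c1O | target

**Step count and risks**

Total steps: 12. Longest linear sequence: 7 steps (4, 5, 6, 7, 8, 11, 12 from resorcinol; the branch 1, 2, 3, 7, 8, 11, 12 from 2-bromophenol is equally long).

The three steps most likely to fail:

- **Step 11, the proposed new C–H alkenylation.** It may give mixtures with the C6 position or low conversion on this advanced arene. The fallback prefunctionalises C5 with known chemistry. It sets out from 17: sterically controlled iridium-catalysed C–H borylation ([Ir(OMe)(cod)]2, 4,4'-di-tert-butyl-2,2'-bipyridine, B2pin2, THF, 80 °C) gives methyl (2R,3R)-2-[4-(2,2-dimethylpropanoyloxy)-3,5-dimethoxyphenyl]-7-methoxy-5-(4,4,5,5-tetramethyl-1,3,2-dioxaborolan-2-yl)-2,3-dihydro-1-benzofuran-3-carboxylate F1. An oxidative boron Heck coupling of this boronate with styrene 21 (Pd(OAc)2, 2,9-dimethyl-1,10-phenanthroline, O2, DMF, 50 °C) comes back to the route at 22.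

- **Step 8, the ring contraction.** Shift of the C2 aryl group (towards an isoflavone), dehydrogenation to the flavone or oxidation of the electron-rich rings by the iodine reagent may compete. The fallback keeps the 1,2-aryl shift but replaces the hypervalent iodine nucleofuge by bromide and a Lewis acid. It sets out from 15: the enol ether 16 (HC(OMe)3, MeOH, TsOH) is trapped with PhNMe3Br3 in MeOH to give 4-[(2S,3S)-3-bromo-4,4,8-trimethoxy-3,4-dihydro-2H-chromen-2-yl]-2,6-dimethoxyphenyl 2,2-dimethylpropanoate F2, with bromine trans to the aryl group. Heating with ZnBr2 in toluene at 100 °C then induces the known Lewis-acid-promoted 1,2-aryl shift of an α-bromo ketal with loss of bromomethane, and comes back to the route at 17.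

- **Step 3, the chromone ring closure.** The aryloxy oxygen is conjugated to the acrylic acid, so the Friedel–Crafts acylation may be sluggish. The fallback closes the ring at the saturated level and dehydrogenates afterwards. It sets out from 2: O-alkylation with 3-bromopropanoic acid (aq. NaOH, reflux) gives 3-(2-methoxyphenoxy)propanoic acid F3, polyphosphoric acid at 80 °C cyclises it to 8-methoxy-2,3-dihydro-4H-chromen-4-one F4, and dehydrogenation with IBX in DMSO at 80 °C comes back to the route at 6.

**Further compounds**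
F1 | step 11 | methyl (2R,3R)-2-[4-(2,2-dimethylpropanoyloxy)-3,5-dimethoxyphenyl]-7-methoxy-5-(4,4,5,5-tetramethyl-1,3,2-dioxaborolan-2-yl)-2,3-dihydro-1-benzofuran-3-carboxylate | COc1cc([C@@H]2Oc3c(OC)cc(B4OC(C)(C)C(C)(C)O4)cc3[C@H]2C(=O)OC)cc(OC)c1OC(=O)C(C)(C)C
F2 | step 8 | 4-[(2S,3S)-3-bromo-4,4,8-trimethoxy-3,4-dihydro-2H-chromen-2-yl]-2,6-dimethoxyphenyl 2,2-dimethylpropanoate | COc1cccc2c1O[C@@H](c1cc(OC)c(OC(=O)C(C)(C)C)c(OC)c1)[C@H](Br)C2(OC)OC
F3 | step 3 | 3-(2-methoxyphenoxy)propanoic acid | COc1ccccc1OCCC(=O)O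
F4 | step 3 | 8-methoxy-2,3-dihydro-4H-chromen-4-one | COc1cccc2c1OCCC2=O
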